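## Structural features

The target is a (2R,3R)-dihydroflavonol: a chroman-4-one in which ring C is fused to the resorcinol-type ring A through C4a and C8a, with a 4-hydroxy-3,5-diprenylphenyl ring B on C2 and a hydroxyl on C3. C2 and C3 are adjacent stereocentres with a trans relation. C3 lies α to the C4 ketone and C2 is a benzylic ether carbon β to it, so base can enolise C3 and open the C2–O1 bond. Each of the three prenyl groups (C8, C3', C5') stands ortho to a phenol, so acid turns them into dimethylchromans. Their trisubstituted alkenes also rule out hydrogenolysis, peracids, osmium reagents and quinone oxidants. The real difficulty is to set two contiguous stereocentres in the absolute sense on a skeleton that tolerates neither strong acid, nor base, nor electrophilic oxidants, and to place three prenyl groups regioselectively on two electron-rich rings. The key step exploits the fact that O1 sits on C8a and C4 on C4a of one phenol, which is the O1=C8a–C4a=C4 pattern of an ortho-quinone methide heterodiene. The trans C2(aryl)–C3(oxygen) unit maps onto an (E)-2-arylvinyl ester, and the C4 oxygen onto the formyl carbon of a salicylaldehyde.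

## Logic of the disconnections

20 ⇐ 19 ⇐ 18. The last cuts are two aryl O–Si bonds and the C3 O–acyl bond. They are cut last because 20 survives neither base nor acid. This demands a non-basic deacylation (18 to 19) while the phenols are still capped, and a buffered fluoride step (19 to 20). A carbonate/methanol deacylation is avoided: it would strip the aryl silyl ethers and expose the ketol to base.

18 ⇐ 17 ⇐ 16. The C4 carbonyl is traced back to a C4 hydroxyl and then to a C4 methyl ether. The gain is that C4 may enter at the acetal oxidation level that the cycloaddition delivers. The forward steps need an ionising exchange at C4 that leaves the neighbouring acetate in place, and a neutral oxidation.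

16 ⇐ 4 + 12 + 13 (through 14 and 15). The bonds C4–C3 and O1–C2 are cut, which opens ring C and removes C2, C3 and C4 as stereocentres at once. It splits the molecule into two halves of similar size. The cycloaddition creates three stereocentres, not two. The C2/C3 configuration is linked to the face of the heterodiene only through the endo/exo preference, so a C4 epimer need not share the C2/C3 sense of the main product. The forward step must therefore be regioselective, chemoselective over six alkenes, enantioselective and diastereoselective, and 16 must be a single diastereomer before C4 is erased.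

4 ⇐ 3 ⇐ 1 + 2. The 4-O–Si bond and then the C3–prenyl bond are cut. This leads back to two commodity chemicals in two steps. The price is a C-alkylation whose regiochemistry relies on the position between the two oxygens being the most nucleophilic.

12 ⇐ 11 ⇐ 9 ⇐ 8. The enol C–O bond is cut to a C–B bond, the C–B and C–H bonds across the alkene are cut to an alkyne, and the alkyne carbon is cut from an aldehyde. The reason is geometry: enolisation of an arylacetaldehyde would give both alkene isomers, whereas syn hydroboration followed by stereoretentive C–O coupling fixes the (E) alkene. The demand is that the boron chemistry spares the two prenyl alkenes and the aryl silyl ether.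

8 ⇐ 6 + 7 ⇐ 5. Both aryl–prenyl bonds are cut at once, back to a dibromide whose halogens mark the two positions. The phenol is silylated first, because the silyl ether is needed through to the end. In 6 it is flanked by two bromines and para to a formyl group, so it is labile, and the coupling must run under neutral conditions.

## Other disconnections considered

Alternative 1: The cut runs through ring A (C4a–C5 and C8–C8a), so ring C is made first and ring A is annulated onto it. In the forward sense the sulfinyl dihydropyranone A2 already holds C2, C3 and the sulfinyl group on the future C4a. It would take up the 1-methoxy-3-silyloxy diene A3 across its C4a=C8a bond in a Diels–Alder reaction. Loss of benzenesulfenic acid and methanol would aromatise ring A and give the protected flavanone A1 with the C7 hydroxyl free.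
- In favour: the ring A pattern (oxygen on C7, prenyl on C8) is written into A3 and does not depend on substitution of a resorcinol. The C4 ketone is present from the start. Neither stereocentre is formed or touched in the key step.
- Against: both stereocentres must be built beforehand on a small ring in which C3 is α to a ketone and C2–O1 belongs to a vinylogous ester. The sulfoxide adds a stereogenic sulfur that is thrown away. A3 is a skipped, acid-sensitive silyl enol ether that must be geometrically pure. Addition to a fully substituted, sulfinyl-bearing alkene carbon would need heat, which invites early sulfoxide elimination and epimerisation at C3.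
- Comparison: it is better on the regiochemistry of ring A and on redox economy after the key step. It is equal in rings and skeletal bonds formed (one ring, two bonds). It creates no stereocentre, so the stereochemical problem moves into the synthesis of A2, which should cost clearly more steps than the seven that lead to 4 and 12. Mechanistically it trades an ionic, catalyst-controlled cycloaddition of uncertain selectivity for a thermal one of predictable regiochemistry but doubtful thermal tolerance. Its end game needs an acidic MOM cleavage next to prenyl phenols, which the silyl-only end game avoids.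

Alternative 2: The cuts are C4a–C4, C4–C3 and O1–C2, all three around one molecule of carbon monoxide. PdCl2(PPh3)2 (a divalent palladium precatalyst that enters the cycle as zerovalent palladium) in diethylamine would join the iodophenol A5, CO and the ring B alkyne A6 to an alkynyl ketone. The phenol then closes this in a 6-endo-dig conjugate addition to the flavone A4.
- In favour: the reaction type is well established for flavones and highly convergent. It forms the ring and three skeletal bonds in one operation and tolerates prenyl alkenes and MOM ethers. A6 is the MOM analogue of 9, so the ring B chemistry is shared.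
- Against: A4 is flat and has neither the C3 oxygen nor a stereocentre. The C2=C3 bond would have to be reduced enantioselectively beside three prenyl alkenes, and C3 hydroxylated trans through an enolate that can expel the ring phenoxide. The 5-exo closure to an aurone competes, and the MOM groups must finally leave under acid.
- Comparison: on reliability of the key step, convergence and number of bonds made it is the better plan. On stereocentres (none against two that persist) and on what remains after the key step it is worse. The total step count should be higher, because the stereochemistry needs two further selective steps on a fragile core.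

Alternative 3: The cut is the single bond C4–C4a; O1–C2 and both stereocentres are in place before the ring is closed. The bromo Weinreb amide A8 would undergo bromine–lithium exchange with n-BuLi at low temperature. The aryllithium adds to the N-methoxy-N-methyl amide, whose chelated adduct collapses only on work-up, and gives the protected flavanone A7 directly at the ketone level.
- In favour: it is a purely anionic, well-precedented ring closure (Parham cyclisation). The ketone arises without redox adjustment, which is better than the two-step C4 adjustment of the chosen plan. The configuration of A7 is simply that of A8, so the absolute configuration is more predictable.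
- Against: A8 needs an aryl ether bond from a hindered ortho-bromo, ortho-prenyl phenol to a benzylic carbon activated by an electron-rich ring, made with defined configuration. Displacements at such a carbon tend to ionise. In the key step the organolithium can act as a base: deprotonation α to the amide would expel the β-aryloxide, the MOM ethers direct ortho-lithiation, and the benzylic–allylic CH2 groups are further acidic sites.
- Comparison: one ring and one bond against one ring and two bonds; no stereocentre set against two. The stereocentres would have to come from an earlier asymmetric reaction that distinguishes a cinnamate-type alkene from prenyl alkenes, and the route is linear, so more steps are expected. The final acidic MOM removal is again less safe than buffered desilylation.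

Key step: step 8

Assumption: the phosphoric acid is taken as the antipode that leads to the (2R,3R) series and 16 is drawn as the 2,4-cis (4R) epimer expected from an aryl-endo transition state; the sense of induction cannot be predicted, and the hand of the acid would be chosen by trial.

## Route

Step 1
Reactants: 1 2,4-dihydroxybenzaldehyde; 2 prenyl bromide (1-bromo-3-methylbut-2-ene)
Product: 3 2,4-dihydroxy-3-(3-methylbut-2-en-1-yl)benzaldehyde
Conditions: KOH (10% aq.), 0 °C to rt
Reagents that add atoms: none
Why: Nuclear C-alkylation of the resorcinol phenoxide in water, where solvation of oxygen favours carbon attack and the position between the two oxygens is the most nucleophilic. The C5 and O-alkylated isomers are expected as by-products and are removed by chromatography.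

Step 2
Reactants: 3 2,4-dihydroxy-3-(3-methylbut-2-en-1-yl)benzaldehyde
Product: 4 4-[(tert-butyldimethylsilyl)oxy]-2-hydroxy-3-(3-methylbut-2-en-1-yl)benzaldehyde
Conditions: TBSCl (1.05 equiv), imidazole, CH2Cl2, 0 °C
Reagents that add atoms: tert-butyldimethylsilyl chloride, CC(C)(C)[Si](C)(C)Cl
Why: Selective O-silylation: the 2-hydroxyl is tied up in a hydrogen bond to the formyl group, so the 4-hydroxyl reacts first.

Step 3
Reactants: 5 3,5-dibromo-4-hydroxybenzaldehyde
Product: 6 3,5-dibromo-4-[(tert-butyldimethylsilyl)oxy]benzaldehyde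
Conditions: TBSCl, imidazole, DMF, rt
Reagents that add atoms: tert-butyldimethylsilyl chloride, CC(C)(C)[Si](C)(C)Cl
Why: Standard phenol silylation. The product is an electron-poor aryl silyl ether and is kept away from base and fluoride until the bromines are replaced.

Step 4
Reactants: 6 3,5-dibromo-4-[(tert-butyldimethylsilyl)oxy]benzaldehyde; 7 tributyl(3-methylbut-2-en-1-yl)stannane (2.4 equiv)
Product: 8 4-[(tert-butyldimethylsilyl)oxy]-3,5-bis(3-methylbut-2-en-1-yl)benzaldehyde
Conditions: Pd(PPh3)4 (5 mol%), PhMe, 100 °C
Reagents that add atoms: none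
Why: Double Stille coupling: zerovalent palladium inserts into each C–Br bond (activated by the para formyl group), and the allylic stannane should transfer the prenyl group mainly through its unsubstituted terminus. The neutral, non-nucleophilic medium preserves the aldehyde and the labile silyl ether.

Step 5
Reactants: 8 4-[(tert-butyldimethylsilyl)oxy]-3,5-bis(3-methylbut-2-en-1-yl)benzaldehyde
Product: 9 tert-butyl[4-ethynyl-2,6-bis(3-methylbut-2-en-1-yl)phenoxy]dimethylsilane
Conditions: Me3SiCHN2, LiN(i-Pr)2, THF, −78 °C to rt; H2O
Reagents that add atoms: trimethylsilyldiazomethane, C[Si](C)(C)C=[N+]=[N-]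
Why: Colvin homologation: the lithiated diazo compound adds to the aldehyde, Peterson-type elimination gives a diazoalkene, and loss of N2 with 1,2-hydrogen shift gives the terminal alkyne. No methanolic base is present, so the aryl silyl ether should survive.

Step 6
Reactants: 9 tert-butyl[4-ethynyl-2,6-bis(3-methylbut-2-en-1-yl)phenoxy]dimethylsilane
Product: 11 [(E)-2-{4-[(tert-butyldimethylsilyl)oxy]-3,5-bis(3-methylbut-2-en-1-yl)phenyl}ethenyl]boronic acid, via catechol alkenylboronate 10 (not isolated)
Conditions: catecholborane (1.2 equiv), THF, 70 °C; then H2O, rt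
Reagents that add atoms: catecholborane, B1Oc2ccccc2O1; water, O
Why: Uncatalysed hydroboration of a terminal alkyne is syn and anti-Markovnikov, which fixes the (E) geometry. The trisubstituted prenyl alkenes should not react with catecholborane at this temperature, and water hydrolyses the catechol ester.

Step 7
Reactants: 11 [(E)-2-{4-[(tert-butyldimethylsilyl)oxy]-3,5-bis(3-methylbut-2-en-1-yl)phenyl}ethenyl]boronic acid
Product: 12 (E)-2-{4-[(tert-butyldimethylsilyl)oxy]-3,5-bis(3-methylbut-2-en-1-yl)phenyl}ethenyl acetate
Conditions: AcOH (3 equiv), Cu(OTf)2 (20 mol%), DMAP, 4 Å MS, O2 (1 atm), MeCN, 40 °C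
Reagents that add atoms: acetic acid, CC(=O)O
Why: Chan–Lam–Evans enol esterification: the alkenyl group passes from boron to divalent copper, oxidation to trivalent copper is followed by C–O reductive elimination with retention of alkene geometry. The (E) enol acetate is thus made without an enolisation step.

Step 8
Reactants: 4 4-[(tert-butyldimethylsilyl)oxy]-2-hydroxy-3-(3-methylbut-2-en-1-yl)benzaldehyde; 12 (E)-2-{4-[(tert-butyldimethylsilyl)oxy]-3,5-bis(3-methylbut-2-en-1-yl)phenyl}ethenyl acetate (1.3 equiv); 13 trimethyl orthoformate (2 equiv)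
Product: 16 (2R,3S,4R)-7-[(tert-butyldimethylsilyl)oxy]-2-{4-[(tert-butyldimethylsilyl)oxy]-3,5-bis(3-methylbut-2-en-1-yl)phenyl}-4-methoxy-8-(3-methylbut-2-en-1-yl)chroman-3-yl acetate, via salicylaldehyde dimethyl acetal 14 (not isolated), via 4-methoxy ortho-quinone methide 15 (not isolated)
Conditions: 3,3'-bis(2,4,6-triisopropylphenyl)-1,1'-binaphthyl-2,2'-diyl hydrogen phosphate (10 mol%, antipode giving (2R,3S,4R)-16), 5 Å MS, PhMe, −20 to 0 °C; chromatography to one diastereomer
Reagents that add atoms: none
Why: Proposed new method: the acid turns 4 and 13 into acetal 14 and ionises it to the O-protonated form of the methoxy ortho-quinone methide 15, held as a contact ion pair in which the phosphate also hydrogen-bonds the phenol; the closest known reaction type is the Brønsted-acid-promoted [4+2] cycloaddition of ortho-quinone methides from salicylaldehyde acetals or 2-hydroxybenzyl alcohols with styrenes, which has chiral phosphoric acid variants but has not been shown enantioselectively with an enol ester. The enol acetate 12 should attack the cationic carbon (future C4) through its acetoxy-bearing carbon, because the charge that builds up on the other alkene carbon is benzylic to the electron-rich ring B while the acyl group keeps the enol oxygen a weak donor, and the phenol oxygen then bonds to that benzylic carbon. Ring C is thus closed by an asynchronous inverse-electron-demand oxa-[4+2] cycloaddition (C4–C3 leading, O1–C2 following), whose stepwise limit is a Prins-type addition followed by capture of the benzylic cation by the phenol oxygen. The trans C2/C3 relation comes from suprafacial addition to the (E) alkene and, in the stepwise limit, from ring closure through the conformer with both substituents equatorial. The absolute configuration at C3 is fixed when one enol face meets the ion-paired heterodiene under control of the chiral phosphate, C2 follows from C3, and C4 should arise 2,4-cis from an aryl-endo transition state. Because the C2/C3 sense is tied to the heterodiene face only through this endo/exo preference, 16 is purified to a single diastereomer before C4 is erased. The step needs regioselectivity (aryl outweighing acetoxy as donor, secured by the 4-silyloxy-3,5-dialkylphenyl group), chemoselectivity for the conjugated enol acetate over the isolated prenyl alkenes (secured by its higher nucleophilicity and its excess), and an acid too weak to cyclise the ortho-prenyl phenol of 4 (secured by the phosphoric acid at low temperature).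

Step 9
Reactants: 16 (2R,3S,4R)-7-[(tert-butyldimethylsilyl)oxy]-2-{4-[(tert-butyldimethylsilyl)oxy]-3,5-bis(3-methylbut-2-en-1-yl)phenyl}-4-methoxy-8-(3-methylbut-2-en-1-yl)chroman-3-yl acetate
Product: 17 (2R,3S)-7-[(tert-butyldimethylsilyl)oxy]-2-{4-[(tert-butyldimethylsilyl)oxy]-3,5-bis(3-methylbut-2-en-1-yl)phenyl}-4-hydroxy-8-(3-methylbut-2-en-1-yl)chroman-3-yl acetate (C4 epimers)
Conditions: CSA (20 mol%), MeCN–H2O (9:1), rt
Reagents that add atoms: water, O
Why: Ionising solvolysis: mild acid regenerates the C4 cation, which is stabilised by O1 and the C7 oxygen, and the large excess of water captures it. The C4 configuration is of no consequence, and the aryl silyl ethers and the prenyl groups (no free ortho phenol) should tolerate the conditions.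

Step 10
Reactants: 17 (2R,3S)-7-[(tert-butyldimethylsilyl)oxy]-2-{4-[(tert-butyldimethylsilyl)oxy]-3,5-bis(3-methylbut-2-en-1-yl)phenyl}-4-hydroxy-8-(3-methylbut-2-en-1-yl)chroman-3-yl acetate
Product: 18 (2R,3R)-7-[(tert-butyldimethylsilyl)oxy]-2-{4-[(tert-butyldimethylsilyl)oxy]-3,5-bis(3-methylbut-2-en-1-yl)phenyl}-8-(3-methylbut-2-en-1-yl)-4-oxochroman-3-yl acetate
Conditions: Dess–Martin periodinane, pyridine, CH2Cl2, 0 °C to rt
Reagents that add atoms: none
Why: Dess–Martin oxidation of a secondary benzylic alcohol under buffered, neutral conditions. Both C4 epimers converge on one ketone, and alkenes, silyl ethers and the C3 centre are not touched.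

Step 11
Reactants: 18 (2R,3R)-7-[(tert-butyldimethylsilyl)oxy]-2-{4-[(tert-butyldimethylsilyl)oxy]-3,5-bis(3-methylbut-2-en-1-yl)phenyl}-8-(3-methylbut-2-en-1-yl)-4-oxochroman-3-yl acetate
Product: 19 (2R,3R)-7-[(tert-butyldimethylsilyl)oxy]-2-{4-[(tert-butyldimethylsilyl)oxy]-3,5-bis(3-methylbut-2-en-1-yl)phenyl}-3-hydroxy-8-(3-methylbut-2-en-1-yl)chroman-4-one
Conditions: Sc(OTf)3 (20 mol%), MeOH–THF–H2O, 30 °C
Reagents that add atoms: none
Why: Lewis-acid-catalysed transesterification of an α-acetoxy ketone: chelation of scandium between the ketone and the ester activates this acetate selectively. No base is present, so neither enolisation at C3 nor opening of the C2–O1 bond is expected, and the phenols stay capped so the prenyl groups cannot cyclise.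

Step 12
Reactants: 19 (2R,3R)-7-[(tert-butyldimethylsilyl)oxy]-2-{4-[(tert-butyldimethylsilyl)oxy]-3,5-bis(3-methylbut-2-en-1-yl)phenyl}-3-hydroxy-8-(3-methylbut-2-en-1-yl)chroman-4-one
Product: 20 (2R,3R)-3,7-dihydroxy-2-[4-hydroxy-3,5-bis(3-methylbut-2-en-1-yl)phenyl]-8-(3-methylbut-2-en-1-yl)chroman-4-one
Conditions: n-Bu4NF, AcOH (1:1.2), THF, 0 °C to rt
Reagents that add atoms: none
Why: Fluoride cleavage of the two aryl silyl ethers. The acetic acid buffer keeps the liberated phenols protonated, which protects the dihydroflavonol from base-induced epimerisation and ring opening, and is too weak to cyclise the prenyl phenols.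

## Compound list

1 | 2,4-dihydroxybenzaldehyde | O=Cc1ccc(O)cc1O | starting material
2 | prenyl bromide (1-bromo-3-methylbut-2-ene) | CC(C)=CCBr | starting material
3 | 2,4-dihydroxy-3-(3-methylbut-2-en-1-yl)benzaldehyde | O=Cc1ccc(O)c(CC=C(C)C)c1O | intermediate
4 | 4-[(tert-butyldimethylsilyl)oxy]-2-hydroxy-3-(3-methylbut-2-en-1-yl)benzaldehyde | O=Cc1ccc(O[Si](C)(C)C(C)(C)C)c(CC=C(C)C)c1O | intermediate
5 | 3,5-dibromo-4-hydroxybenzaldehyde | O=Cc1cc(Br)c(O)c(Br)c1 | starting material
6 | 3,5-dibromo-4-[(tert-butyldimethylsilyl)oxy]benzaldehyde | O=Cc1cc(Br)c(O[Si](C)(C)C(C)(C)C)c(Br)c1 | intermediate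
7 | tributyl(3-methylbut-2-en-1-yl)stannane | CCCC[Sn](CCCC)(CCCC)CC=C(C)C | starting material
8 | 4-[(tert-butyldimethylsilyl)oxy]-3,5-bis(3-methylbut-2-en-1-yl)benzaldehyde | O=Cc1cc(CC=C(C)C)c(O[Si](C)(C)C(C)(C)C)c(CC=C(C)C)c1 | intermediate
9 | tert-butyl[4-ethynyl-2,6-bis(3-methylbut-2-en-1-yl)phenoxy]dimethylsilane | C#Cc1cc(CC=C(C)C)c(O[Si](C)(C)C(C)(C)C)c(CC=C(C)C)c1 | intermediate
10 | 2-[(E)-2-{4-[(tert-butyldimethylsilyl)oxy]-3,5-bis(3-methylbut-2-en-1-yl)phenyl}ethenyl]-1,3,2-benzodioxaborole | CC(C)=CCc1cc(/C=C/B2Oc3ccccc3O2)cc(CC=C(C)C)c1O[Si](C)(C)C(C)(C)C | intermediate (not isolated)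
11 | [(E)-2-{4-[(tert-butyldimethylsilyl)oxy]-3,5-bis(3-methylbut-2-en-1-yl)phenyl}ethenyl]boronic acid | CC(C)=CCc1cc(/C=C/B(O)O)cc(CC=C(C)C)c1O[Si](C)(C)C(C)(C)C | intermediate
12 | (E)-2-{4-[(tert-butyldimethylsilyl)oxy]-3,5-bis(3-methylbut-2-en-1-yl)phenyl}ethenyl acetate | CC(=O)O/C=C/c1cc(CC=C(C)C)c(O[Si](C)(C)C(C)(C)C)c(CC=C(C)C)c1 | intermediate
13 | trimethyl orthoformate | COC(OC)OC | starting material
14 | 3-[(tert-butyldimethylsilyl)oxy]-6-(dimethoxymethyl)-2-(3-methylbut-2-en-1-yl)phenol | COC(OC)c1ccc(O[Si](C)(C)C(C)(C)C)c(CC=C(C)C)c1O | intermediate (not isolated)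
15 | 3-[(tert-butyldimethylsilyl)oxy]-6-(methoxymethylidene)-2-(3-methylbut-2-en-1-yl)cyclohexa-2,4-dien-1-one (reacts as its O-protonated oxocarbenium phosphate) | COC=C1C=CC(O[Si](C)(C)C(C)(C)C)=C(CC=C(C)C)C1=O | intermediate (not isolated)
16 | (2R,3S,4R)-7-[(tert-butyldimethylsilyl)oxy]-2-{4-[(tert-butyldimethylsilyl)oxy]-3,5-bis(3-methylbut-2-en-1-yl)phenyl}-4-methoxy-8-(3-methylbut-2-en-1-yl)chroman-3-yl acetate | CC(C)=CCc1cc([C@H]2Oc3c(ccc(O[Si](C)(C)C(C)(C)C)c3CC=C(C)C)[C@@H](OC)[C@@H]2OC(C)=O)cc(CC=C(C)C)c1O[Si](C)(C)C(C)(C)C | intermediate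
17 | (2R,3S)-7-[(tert-butyldimethylsilyl)oxy]-2-{4-[(tert-butyldimethylsilyl)oxy]-3,5-bis(3-methylbut-2-en-1-yl)phenyl}-4-hydroxy-8-(3-methylbut-2-en-1-yl)chroman-3-yl acetate (C4 epimers) | CC(C)=CCc1cc([C@H]2Oc3c(ccc(O[Si](C)(C)C(C)(C)C)c3CC=C(C)C)C(O)[C@@H]2OC(C)=O)cc(CC=C(C)C)c1O[Si](C)(C)C(C)(C)C | intermediate
18 | (2R,3R)-7-[(tert-butyldimethylsilyl)oxy]-2-{4-[(tert-butyldimethylsilyl)oxy]-3,5-bis(3-methylbut-2-en-1-yl)phenyl}-8-(3-methylbut-2-en-1-yl)-4-oxochroman-3-yl acetate | CC(C)=CCc1cc([C@H]2Oc3c(ccc(O[Si](C)(C)C(C)(C)C)c3CC=C(C)C)C(=O)[C@@H]2OC(C)=O)cc(CC=C(C)C)c1O[Si](C)(C)C(C)(C)C | intermediate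
19 | (2R,3R)-7-[(tert-butyldimethylsilyl)oxy]-2-{4-[(tert-butyldimethylsilyl)oxy]-3,5-bis(3-methylbut-2-en-1-yl)phenyl}-3-hydroxy-8-(3-methylbut-2-en-1-yl)chroman-4-one | CC(C)=CCc1cc([C@H]2Oc3c(ccc(O[Si](C)(C)C(C)(C)C)c3CC=C(C)C)C(=O)[C@@H]2O)cc(CC=C(C)C)c1O[Si](C)(C)C(C)(C)C | intermediate
20 | (2R,3R)-3,7-dihydroxy-2-[4-hydroxy-3,5-bis(3-methylbut-2-en-1-yl)phenyl]-8-(3-methylbut-2-en-1-yl)chroman-4-one | CC(C)=CCc1cc([C@H]2Oc3c(ccc(O)c3CC=C(C)C)C(=O)[C@@H]2O)cc(CC=C(C)C)c1O | target

## Step count and least certain steps

Total: 12 steps. Longest linear sequence: 10 steps (steps 3 to 12, from 5 to 20); the ring A branch (steps 1 and 2) joins at step 8.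

Step 8 (key step). The most likely failure is loss of selectivity: capture of the oxocarbenium by a prenyl alkene, acid-induced closure of the ortho-prenyl phenol of 4, methanolysis of the enol acetate, or weak facial and endo/exo discrimination that leaves C2/C3 with low enantiomeric purity. This is because the nucleophile carries an electron-withdrawing acetoxy group on its attacking carbon, and the catalyst has to order an intermolecular ion-pair reaction for which no direct model exists. The fallback uses known chemistry and closes ring C by the chalcone epoxide route; it sets out from 8 and comes back to the route at 20.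
- 8 is desilylated (n-Bu4NF, AcOH) to 4-hydroxy-3,5-bis(3-methylbut-2-en-1-yl)benzaldehyde F1 and protected (MOMCl, i-Pr2NEt) as 4-(methoxymethoxy)-3,5-bis(3-methylbut-2-en-1-yl)benzaldehyde F2.
- Commercial 2,4-dihydroxyacetophenone is C-prenylated with 2 (aq. KOH) to 1-[2,4-dihydroxy-3-(3-methylbut-2-en-1-yl)phenyl]ethanone F3 and converted (NaH, MOMCl) into 1-[2,4-bis(methoxymethoxy)-3-(3-methylbut-2-en-1-yl)phenyl]ethanone F4.
- Claisen–Schmidt condensation of F2 with F4 (KOH, EtOH) should give (E)-1-[2,4-bis(methoxymethoxy)-3-(3-methylbut-2-en-1-yl)phenyl]-3-[4-(methoxymethoxy)-3,5-bis(3-methylbut-2-en-1-yl)phenyl]prop-2-en-1-one F5.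
- Juliá–Colonna epoxidation (poly-L-leucine, urea–H2O2, DBU, THF) is a nucleophilic epoxidation that touches only the enone. It should give [2,4-bis(methoxymethoxy)-3-(3-methylbut-2-en-1-yl)phenyl]{(2R,3S)-3-[4-(methoxymethoxy)-3,5-bis(3-methylbut-2-en-1-yl)phenyl]oxiran-2-yl}methanone F6.
- HCl in MeOH–THF at gentle warmth then removes the three MOM groups, and the freed 2'-phenol opens the epoxide at the benzylic carbon with inversion to give 20. The price is an acidic last step next to prenyl phenols.

Step 7. Protodeboronation, oxidative homocoupling to a diene or over-oxidation of the electron-rich styrene may outrun C–O bond formation, because the alkenylboronic acid is electron-rich and the coupling runs under O2 with copper. The fallback sets out from 8 and comes back at 12.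
- Wittig reaction with Ph3P(CH2OMe)Cl and KN(SiMe3)2 gives tert-butyl[4-(2-methoxyethenyl)-2,6-bis(3-methylbut-2-en-1-yl)phenoxy]dimethylsilane F7 as an alkene mixture.
- Dilute aqueous HCl in THF hydrolyses it to {4-[(tert-butyldimethylsilyl)oxy]-3,5-bis(3-methylbut-2-en-1-yl)phenyl}acetaldehyde F8.
- Enol acetylation (Ac2O, KOAc, heat) then gives the enol acetate as a mixture of alkene isomers, from which 12 is separated by chromatography. The price is poor geometric control.

Step 4. The second coupling may stall, the prenyl group may be delivered with allylic transposition (1,1-dimethylallyl instead of prenyl), or the activated silyl ether may be lost on heating. The cause is that both positions are ortho to a bulky silyloxy group and the allyl-palladium intermediate can eliminate at either terminus. The fallback sets out from 6 and comes back at 8.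
- Double Stille coupling with allyltributylstannane (Pd(PPh3)4, PhMe) has no regiochemical ambiguity and gives 3,5-diallyl-4-[(tert-butyldimethylsilyl)oxy]benzaldehyde F9.
- Cross-metathesis with 2-methylbut-2-ene (second-generation Grubbs catalyst, RuCl2(=CHPh)(H2IMes)(PCy3), CH2Cl2, 40 °C) converts both allyl groups into prenyl groups and gives 8.

Step 1. Alkylation at C5, at oxygen, or twice is the likely failure, because the phenoxide is an ambident nucleophile with two activated ring positions. The fallback sets out from 1 and comes back at 3.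
- Selective 4-O-allylation (allyl bromide, K2CO3, acetone) gives 4-(allyloxy)-2-hydroxybenzaldehyde F10.
- Claisen rearrangement (N,N-diethylaniline, 190 °C) is directed to the position between the oxygens by the chelated 2-hydroxyl and gives 3-allyl-2,4-dihydroxybenzaldehyde F11.
- Cross-metathesis with 2-methylbut-2-ene (second-generation Grubbs catalyst, RuCl2(=CHPh)(H2IMes)(PCy3)) gives 3.

Step 11. The chelation-assisted methanolysis may be slow on this hindered, lipophilic substrate. Forcing it risks epimerisation or hydration of a prenyl group. The same acetate may already have migrated to O4 by neighbouring-group participation during the C4 exchange of step 9. The fallback removes the acetate before C4 is touched; it sets out from 16 and comes back at 20.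
- i-Bu2AlH (CH2Cl2, −78 °C) cleaves the acetate to (2R,3S,4R)-7-[(tert-butyldimethylsilyl)oxy]-2-{4-[(tert-butyldimethylsilyl)oxy]-3,5-bis(3-methylbut-2-en-1-yl)phenyl}-4-methoxy-8-(3-methylbut-2-en-1-yl)chroman-3-ol F12.
- TBSOTf and 2,6-lutidine give the 3-O-silyl ether, (2R,3S,4R)-3,7-bis[(tert-butyldimethylsilyl)oxy]-2-{4-[(tert-butyldimethylsilyl)oxy]-3,5-bis(3-methylbut-2-en-1-yl)phenyl}-4-methoxy-8-(3-methylbut-2-en-1-yl)chroman F13.
- CSA in MeCN–H2O exchanges the methyl ether to give (2R,3S)-3,7-bis[(tert-butyldimethylsilyl)oxy]-2-{4-[(tert-butyldimethylsilyl)oxy]-3,5-bis(3-methylbut-2-en-1-yl)phenyl}-8-(3-methylbut-2-en-1-yl)chroman-4-ol F14 (C4 epimers).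
- Dess–Martin periodinane gives (2R,3R)-3,7-bis[(tert-butyldimethylsilyl)oxy]-2-{4-[(tert-butyldimethylsilyl)oxy]-3,5-bis(3-methylbut-2-en-1-yl)phenyl}-8-(3-methylbut-2-en-1-yl)chroman-4-one F15.
- n-Bu4NF buffered with AcOH removes all three silyl groups to give 20.

## Further compounds

F1 | step 8 | 4-hydroxy-3,5-bis(3-methylbut-2-en-1-yl)benzaldehyde | O=Cc1cc(CC=C(C)C)c(O)c(CC=C(C)C)c1
F2 | step 8 | 4-(methoxymethoxy)-3,5-bis(3-methylbut-2-en-1-yl)benzaldehyde | COCOc1c(CC=C(C)C)cc(C=O)cc1CC=C(C)C
F3 | step 8 | 1-[2,4-dihydroxy-3-(3-methylbut-2-en-1-yl)phenyl]ethanone | CC(=O)c1ccc(O)c(CC=C(C)C)c1O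
F4 | step 8 | 1-[2,4-bis(methoxymethoxy)-3-(3-methylbut-2-en-1-yl)phenyl]ethanone | COCOc1ccc(C(C)=O)c(OCOC)c1CC=C(C)C
F5 | step 8 | (E)-1-[2,4-bis(methoxymethoxy)-3-(3-methylbut-2-en-1-yl)phenyl]-3-[4-(methoxymethoxy)-3,5-bis(3-methylbut-2-en-1-yl)phenyl]prop-2-en-1-one | COCOc1ccc(C(=O)/C=C/c2cc(CC=C(C)C)c(OCOC)c(CC=C(C)C)c2)c(OCOC)c1CC=C(C)C
F6 | step 8 | [2,4-bis(methoxymethoxy)-3-(3-methylbut-2-en-1-yl)phenyl]{(2R,3S)-3-[4-(methoxymethoxy)-3,5-bis(3-methylbut-2-en-1-yl)phenyl]oxiran-2-yl}methanone | COCOc1ccc(C(=O)[C@@H]2O[C@H]2c3cc(CC=C(C)C)c(OCOC)c(CC=C(C)C)c3)c(OCOC)c1CC=C(C)C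
F7 | step 7 | tert-butyl[4-(2-methoxyethenyl)-2,6-bis(3-methylbut-2-en-1-yl)phenoxy]dimethylsilane (alkene isomers) | COC=Cc1cc(CC=C(C)C)c(O[Si](C)(C)C(C)(C)C)c(CC=C(C)C)c1
F8 | step 7 | {4-[(tert-butyldimethylsilyl)oxy]-3,5-bis(3-methylbut-2-en-1-yl)phenyl}acetaldehyde | O=CCc1cc(CC=C(C)C)c(O[Si](C)(C)C(C)(C)C)c(CC=C(C)C)c1
F9 | step 4 | 3,5-diallyl-4-[(tert-butyldimethylsilyl)oxy]benzaldehyde | C=CCc1cc(C=O)cc(CC=C)c1O[Si](C)(C)C(C)(C)C
F10 | step 1 | 4-(allyloxy)-2-hydroxybenzaldehyde | C=CCOc1ccc(C=O)c(O)c1
F11 | step 1 | 3-allyl-2,4-dihydroxybenzaldehyde | C=CCc1c(O)ccc(C=O)c1O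
F12 | step 11 | (2R,3S,4R)-7-[(tert-butyldimethylsilyl)oxy]-2-{4-[(tert-butyldimethylsilyl)oxy]-3,5-bis(3-methylbut-2-en-1-yl)phenyl}-4-methoxy-8-(3-methylbut-2-en-1-yl)chroman-3-ol | CC(C)=CCc1cc([C@H]2Oc3c(ccc(O[Si](C)(C)C(C)(C)C)c3CC=C(C)C)[C@@H](OC)[C@@H]2O)cc(CC=C(C)C)c1O[Si](C)(C)C(C)(C)C
F13 | step 11 | (2R,3S,4R)-3,7-bis[(tert-butyldimethylsilyl)oxy]-2-{4-[(tert-butyldimethylsilyl)oxy]-3,5-bis(3-methylbut-2-en-1-yl)phenyl}-4-methoxy-8-(3-methylbut-2-en-1-yl)chroman | CC(C)=CCc1cc([C@H]2Oc3c(ccc(O[Si](C)(C)C(C)(C)C)c3CC=C(C)C)[C@@H](OC)[C@@H]2O[Si](C)(C)C(C)(C)C)cc(CC=C(C)C)c1O[Si](C)(C)C(C)(C)C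
F14 | step 11 | (2R,3S)-3,7-bis[(tert-butyldimethylsilyl)oxy]-2-{4-[(tert-butyldimethylsilyl)oxy]-3,5-bis(3-methylbut-2-en-1-yl)phenyl}-8-(3-methylbut-2-en-1-yl)chroman-4-ol (C4 epimers) | CC(C)=CCc1cc([C@H]2Oc3c(ccc(O[Si](C)(C)C(C)(C)C)c3CC=C(C)C)C(O)[C@@H]2O[Si](C)(C)C(C)(C)C)cc(CC=C(C)C)c1O[Si](C)(C)C(C)(C)C
F15 | step 11 | (2R,3R)-3,7-bis[(tert-butyldimethylsilyl)oxy]-2-{4-[(tert-butyldimethylsilyl)oxy]-3,5-bis(3-methylbut-2-en-1-yl)phenyl}-8-(3-methylbut-2-en-1-yl)chroman-4-one | CC(C)=CCc1cc([C@H]2Oc3c(ccc(O[Si](C)(C)C(C)(C)C)c3CC=C(C)C)C(=O)[C@@H]2O[Si](C)(C)C(C)(C)C)cc(CC=C(C)C)c1O[Si](C)(C)C(C)(C)C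
A1 | alternative 1 | (2R,3R)-3-[(tert-butyldimethylsilyl)oxy]-7-hydroxy-2-[4-(methoxymethoxy)-3,5-bis(3-methylbut-2-en-1-yl)phenyl]-8-(3-methylbut-2-en-1-yl)chroman-4-one | CC(C)=CCc1cc([C@H]2Oc3c(ccc(O)c3CC=C(C)C)C(=O)[C@@H]2O[Si](C)(C)C(C)(C)C)cc(CC=C(C)C)c1OCOC
A2 | alternative 1 | (2R,3R)-3-[(tert-butyldimethylsilyl)oxy]-2-[4-(methoxymethoxy)-3,5-bis(3-methylbut-2-en-1-yl)phenyl]-5-(phenylsulfinyl)-2,3-dihydro-4H-pyran-4-one (one sulfur epimer; the sulfur configuration is not carried on) | CC(C)=CCc1cc([C@H]2OC=C(S(=O)c3ccccc3)C(=O)[C@@H]2O[Si](C)(C)C(C)(C)C)cc(CC=C(C)C)c1OCOC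
A3 | alternative 1 | (1E,3Z)-1-methoxy-7-methyl-3-[(trimethylsilyl)oxy]octa-1,3,6-triene | CO/C=C/C(O[Si](C)(C)C)=C/CC=C(C)C
A4 | alternative 2 | 7-(methoxymethoxy)-2-[4-(methoxymethoxy)-3,5-bis(3-methylbut-2-en-1-yl)phenyl]-8-(3-methylbut-2-en-1-yl)-4H-chromen-4-one | CC(C)=CCc1cc(-c2cc(=O)c3ccc(OCOC)c(CC=C(C)C)c3o2)cc(CC=C(C)C)c1OCOC
A5 | alternative 2 | 6-iodo-3-(methoxymethoxy)-2-(3-methylbut-2-en-1-yl)phenol | COCOc1ccc(I)c(O)c1CC=C(C)C
A6 | alternative 2 | 5-ethynyl-2-(methoxymethoxy)-1,3-bis(3-methylbut-2-en-1-yl)benzene | C#Cc1cc(CC=C(C)C)c(OCOC)c(CC=C(C)C)c1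
A7 | alternative 3 | (2R,3R)-3-[(tert-butyldimethylsilyl)oxy]-7-(methoxymethoxy)-2-[4-(methoxymethoxy)-3,5-bis(3-methylbut-2-en-1-yl)phenyl]-8-(3-methylbut-2-en-1-yl)chroman-4-one | CC(C)=CCc1cc([C@H]2Oc3c(ccc(OCOC)c3CC=C(C)C)C(=O)[C@@H]2O[Si](C)(C)C(C)(C)C)cc(CC=C(C)C)c1OCOC
A8 | alternative 3 | (2R,3R)-3-[2-bromo-5-(methoxymethoxy)-6-(3-methylbut-2-en-1-yl)phenoxy]-2-[(tert-butyldimethylsilyl)oxy]-N-methoxy-3-[4-(methoxymethoxy)-3,5-bis(3-methylbut-2-en-1-yl)phenyl]-N-methylpropanamide | CC(C)=CCc1cc([C@@H](Oc2c(Br)ccc(OCOC)c2CC=C(C)C)[C@@H](O[Si](C)(C)C(C)(C)C)C(=O)N(C)OC)cc(CC=C(C)C)c1OCOC
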